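**Plan**

Numbering (3,7-dioxabicyclo[3.3.0]octane): C1 (C–OAc), C2 (CH-guaiacyl), O3, C4H2, C5 (CH), C6 (CH-veratryl), O7, C8H2. Ring A = O3/C2/C1/C5/C4, ring B = O7/C6/C5/C1/C8.
Enabling feature: in ring B the one-carbon branch C4 sits on C5, between the aryl carbinol carbon C6 and the oxygenated C1. Putting C4 back between C5 and C1 turns ring B into the oxane O7–C6–C5–C4–C1–C8. This is a 1-C-aryl-1,5-anhydropentitol whose five carbons are those of D-xylose, and its equatorial C5–O leaving group is antiperiplanar to C4–C1.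
Cuts: acetate and phenol benzyl ether; C1–C2 (Norrish–Yang); O3–C2 (Williamson); return of C1 from C5 to C4 (retro-semipinacol, oxolane to oxane); C6–aryl (Pd-catalysed arylation of di-O-acetyl-D-xylal).
Forward order: the oxane comes from the glycal, ring B arises from it by ring contraction, and ring A is closed last by photocyclisation.
Stereochemistry: the allylic acetate of D-xylal is relayed to C6 by anti arylation. The aryl and silyloxy groups steer OsO4 to the opposite face, and the resulting C5–O bond is inverted in the 1,2-shift, which sets C5. The C5–C4–O3 tether sets C1 (cis fusion), and exo closure sets C2.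

Key step: step 6

Remark: target numbering is kept for all intermediates, so the ring of 3–8 is O7–C6–C5–C4–C1–C8. Compounds 1, 2 and 11 are taken as commercial.

**Step 1**
Reactants: 1 3,4-di-O-acetyl-D-xylal; 2 3,4-dimethoxyphenylboronic acid
Product: 3 (3S,6S)-6-(3,4-dimethoxyphenyl)-3,6-dihydro-2H-pyran-3-yl acetate (aryl and acetoxy cis)
Conditions: Pd(OAc)2 (10 mol %), 2 (1.8 equiv), MeCN, rt
Reagents that add atoms: 3,4-dimethoxyphenylboronic acid (2), COc1ccc(B(O)O)cc1OC
Why: Redox-neutral Heck-type C-glycosylation with Ferrier-type allylic transposition: the arylpalladium acetate formed by transmetalation should add syn across the enol ether on the face opposite the allylic C4 acetate, and anti β-acetoxy elimination returns Pd(OAc)2, so the sacrificed stereocentre is relayed to C6 (S) and the aryl group ends up cis to the surviving C1 acetate.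

**Step 2**
Reactants: 3 (3S,6S)-6-(3,4-dimethoxyphenyl)-3,6-dihydro-2H-pyran-3-yl acetate
Product: 4 (3S,6S)-6-(3,4-dimethoxyphenyl)-3,6-dihydro-2H-pyran-3-ol
Conditions: K2CO3 (0.2 equiv), MeOH, 0 °C to rt
Reagents that add atoms: none
Why: Zemplén-type transesterification; the ester has to go because LiBHEt3 in step 6 would cleave it to an alkoxide on C1 that could fragment (Grob) the very C4–C1 bond that is meant to migrate, and no stereocentre is touched.

**Step 3**
Reactants: 4 (3S,6S)-6-(3,4-dimethoxyphenyl)-3,6-dihydro-2H-pyran-3-ol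
Product: 5 tert-butyl{[(3S,6S)-6-(3,4-dimethoxyphenyl)-3,6-dihydro-2H-pyran-3-yl]oxy}dimethylsilane
Conditions: TBSCl, imidazole, DMF, rt
Reagents that add atoms: tert-butyldimethylsilyl chloride, CC(C)(C)[Si](C)(C)Cl
Why: Imidazole-promoted silylation puts a base- and hydride-stable, non-donating group on the C1 oxygen and adds bulk to the aryl face of the ring.

**Step 4**
Reactants: 5 tert-butyl{[(3S,6S)-6-(3,4-dimethoxyphenyl)-3,6-dihydro-2H-pyran-3-yl]oxy}dimethylsilane
Product: 6 (2R,3S,4R,5R)-5-[(tert-butyldimethylsilyl)oxy]-2-(3,4-dimethoxyphenyl)oxane-3,4-diol (α-D-lyxo pattern)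
Conditions: OsO4 (2 mol %), NMO, aq. acetone, rt
Reagents that add atoms: osmium tetroxide, O=[Os](=O)(=O)=O; N-methylmorpholine N-oxide, C[N+]1([O-])CCOCC1; water, O
Why: Upjohn dihydroxylation: the suprafacial addition of OsO4 should take place on the alkene face opposite the cis-disposed aryl and silyloxy groups, which sets the C5–OH trans to the aryl group (equatorial) and the C4–OH cis to the C5–OH (axial).

**Step 5**
Reactants: 6 (2R,3S,4R,5R)-5-[(tert-butyldimethylsilyl)oxy]-2-(3,4-dimethoxyphenyl)oxane-3,4-diol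
Product: 7 (2R,3S,4S,5R)-5-[(tert-butyldimethylsilyl)oxy]-2-(3,4-dimethoxyphenyl)-4-hydroxyoxan-3-yl trifluoromethanesulfonate
Conditions: Tf2O (1.05 equiv), pyridine, CH2Cl2, −40 °C; cold aqueous work-up, used at once
Reagents that add atoms: trifluoromethanesulfonic anhydride, O=S(=O)(OS(=O)(=O)C(F)(F)F)C(F)(F)F
Why: Regioselective O-sulfonylation of a cis-1,2-diol: in the chair with equatorial aryl the C5–OH is equatorial and should react ahead of the axial C4–OH, which is screened by two syn-axial C–H bonds, so the leaving group lands on C5 with its C–O configuration unchanged.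

**Step 6**
Reactants: 7 (2R,3S,4S,5R)-5-[(tert-butyldimethylsilyl)oxy]-2-(3,4-dimethoxyphenyl)-4-hydroxyoxan-3-yl trifluoromethanesulfonate
Product: 10 [(2S,3R,4S)-4-[(tert-butyldimethylsilyl)oxy]-2-(3,4-dimethoxyphenyl)oxolan-3-yl]methanol, via lithium alkoxide 8 (not isolated), via ring-contracted aldehyde 9 (not isolated)
Conditions: LiBHEt3 (3.5 equiv), THF, −78 to 0 °C; then H2O
Reagents that add atoms: none
Why: LiBHEt3 first deprotonates the axial C4–OH (8); in the chair held by the equatorial C6 aryl group the equatorial C5–OTf bond lies antiperiplanar to the ring bond C4–C1, so the alkoxide pushes C1 from C4 to C5 as triflate leaves, C4 is expelled from the ring as the formyl carbon (9), and a second hydride reduces this β-silyloxy aldehyde at once, before enolisation or β-elimination can set in. The closest known reaction type is the anionic semipinacol (pinacol-type) contraction of vicinal hydroxy sulfonates, known for cyclohexane cis-diol monosulfonates (to cyclopentanecarbaldehydes) and, with LiBHEt3, for pyranoside hydroxy sulfonates (to C-hydroxymethyl furanosides). Ring B (O7–C6–C5–C1–C8) is closed by the new C5–C1 bond in a three-centre 1,2-shift, the migrating σ bond attacking C5 from the rear of the C–OTf bond (exo-tet displacement), not by an end-to-end cyclisation. C5 is inverted, so the CH2OH group takes the face vacated by the triflate, trans to the aryl group (control element: the C5–O configuration set in step 4), while C1 migrates with retention and C6 is untouched. The step needs migration of C4–C1 rather than of the equally antiperiplanar C6–O7 bond (which would leave a veratryl cation), and it must avoid epoxide closure, hydride shift and Grob fragmentation. The anionic push is available only to the bonds on C4, the cis relation of O– and OTf rules out the epoxide, the equatorial C4–H is gauche to the leaving group, and the silyl ether on C1 cannot act as an electron-releasing trigger.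

**Step 7**
Reactants: 11 4-(benzyloxy)-3-methoxybenzyl alcohol
Product: 12 4-(benzyloxy)-3-methoxybenzyl bromide
Conditions: PBr3 (0.4 equiv), Et2O, 0 °C
Reagents that add atoms: phosphorus tribromide, BrP(Br)Br
Why: SN2-type conversion of a primary benzylic alcohol into the bromide through its phosphite ester; the electron-rich bromide is used freshly prepared.

**Step 8**
Reactants: 10 [(2S,3R,4S)-4-[(tert-butyldimethylsilyl)oxy]-2-(3,4-dimethoxyphenyl)oxolan-3-yl]methanol; 12 4-(benzyloxy)-3-methoxybenzyl bromide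
Product: 13 tert-butyl{[(3S,4R,5S)-4-({[4-(benzyloxy)-3-methoxyphenyl]methoxy}methyl)-5-(3,4-dimethoxyphenyl)oxolan-3-yl]oxy}dimethylsilane
Conditions: NaH, Bu4NI (cat.), THF/DMF, 0 °C to rt
Reagents that add atoms: 4-(benzyloxy)-3-methoxybenzyl bromide (12), COc1cc(CBr)ccc1OCc1ccccc1
Why: Williamson ether synthesis on the only free hydroxyl group places C2 and its aryl group on O3; the trans-disposed silyl ether is poorly placed for O-to-O silyl migration and no stereocentre is involved.

**Step 9**
Reactants: 13 tert-butyl{[(3S,4R,5S)-4-({[4-(benzyloxy)-3-methoxyphenyl]methoxy}methyl)-5-(3,4-dimethoxyphenyl)oxolan-3-yl]oxy}dimethylsilane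
Product: 14 (3S,4S,5S)-4-({[4-(benzyloxy)-3-methoxyphenyl]methoxy}methyl)-5-(3,4-dimethoxyphenyl)oxolan-3-ol
Conditions: Bu4NF, THF, rt
Reagents that add atoms: none
Why: Fluoride-induced desilylation, driven by the Si–F bond, frees the C1 hydroxyl; the ethers and stereocentres are inert.

**Step 10**
Reactants: 14 (3S,4S,5S)-4-({[4-(benzyloxy)-3-methoxyphenyl]methoxy}methyl)-5-(3,4-dimethoxyphenyl)oxolan-3-ol
Product: 15 (4R,5S)-4-({[4-(benzyloxy)-3-methoxyphenyl]methoxy}methyl)-5-(3,4-dimethoxyphenyl)oxolan-3-one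
Conditions: Dess–Martin periodinane, CH2Cl2, 0 °C to rt
Reagents that add atoms: none
Why: Dess–Martin oxidation under neutral, non-enolising conditions should give the β-alkoxy ketone without β-elimination, and C5, now α to the carbonyl group, already holds the more stable trans relation to the C6 aryl group.

**Step 11**
Reactants: 15 (4R,5S)-4-({[4-(benzyloxy)-3-methoxyphenyl]methoxy}methyl)-5-(3,4-dimethoxyphenyl)oxolan-3-one
Product: 17 (1S,2R,5R,6S)-2-[4-(benzyloxy)-3-methoxyphenyl]-6-(3,4-dimethoxyphenyl)-3,7-dioxabicyclo[3.3.0]octan-1-ol, via 1,5-biradical 16 (not isolated)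
Conditions: hν (medium-pressure Hg lamp, Pyrex filter, λ > 290 nm), degassed benzene (5 mM), rt
Reagents that add atoms: none
Why: Norrish–Yang photocyclisation of a β-alkoxy ketone: the n,π* excited carbonyl abstracts a δ-hydrogen from the doubly activated benzylic ether CH2 (no γ C–H is within reach) and recombination of biradical 16 forms C1–C2 and closes ring A, the C5–C4–O3 tether forcing bond formation on the C4 face of C1 (cis fusion, OH on the face of the C6 aryl group, C1 S) and the aryl group taking the convex exo position (C2 R).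

**Step 12**
Reactants: 17 (1S,2R,5R,6S)-2-[4-(benzyloxy)-3-methoxyphenyl]-6-(3,4-dimethoxyphenyl)-3,7-dioxabicyclo[3.3.0]octan-1-ol
Product: 18 (1S,2R,5R,6S)-2-[4-(benzyloxy)-3-methoxyphenyl]-6-(3,4-dimethoxyphenyl)-3,7-dioxabicyclo[3.3.0]octan-1-yl acetate
Conditions: Ac2O, DMAP, Et3N, CH2Cl2, reflux
Reagents that add atoms: acetic anhydride, CC(=O)OC(C)=O
Why: DMAP-catalysed acyl transfer is the usual way to esterify a hindered tertiary alcohol; the phenol is still masked, so only the C1–OH can react, and the C1–O bond is not broken, so the configuration is kept.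

**Step 13**
Reactants: 18 (1S,2R,5R,6S)-2-[4-(benzyloxy)-3-methoxyphenyl]-6-(3,4-dimethoxyphenyl)-3,7-dioxabicyclo[3.3.0]octan-1-yl acetate
Product: 19 (1S,2R,5R,6S)-6-(3,4-dimethoxyphenyl)-2-(4-hydroxy-3-methoxyphenyl)-3,7-dioxabicyclo[3.3.0]octan-1-yl acetate (target)
Conditions: H2 (1 atm), Pd/C (10 wt % Pd), EtOAc, rt, stopped after one equivalent of H2
Reagents that add atoms: none
Why: Catalytic hydrogenolysis: the unhindered aryl benzyl ether should be cleaved faster than the two secondary, ring-bound benzylic C–O bonds at C2 and C6, and the acetate is inert.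

**Compound list**

1 | 3,4-di-O-acetyl-D-xylal, (3R,4R)-3,4-dihydro-2H-pyran-3,4-diyl diacetate | CC(=O)O[C@@H]1C=COC[C@H]1OC(C)=O | starting material
2 | 3,4-dimethoxyphenylboronic acid | COc1ccc(B(O)O)cc1OC | starting material
3 | (3S,6S)-6-(3,4-dimethoxyphenyl)-3,6-dihydro-2H-pyran-3-yl acetate | CC(=O)O[C@@H]1CO[C@H](c2ccc(OC)c(OC)c2)C=C1 | intermediate
4 | (3S,6S)-6-(3,4-dimethoxyphenyl)-3,6-dihydro-2H-pyran-3-ol | O[C@@H]1CO[C@H](c2ccc(OC)c(OC)c2)C=C1 | intermediate
5 | tert-butyl{[(3S,6S)-6-(3,4-dimethoxyphenyl)-3,6-dihydro-2H-pyran-3-yl]oxy}dimethylsilane | CC(C)(C)[Si](C)(C)O[C@@H]1CO[C@H](c2ccc(OC)c(OC)c2)C=C1 | intermediate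
6 | (2R,3S,4R,5R)-5-[(tert-butyldimethylsilyl)oxy]-2-(3,4-dimethoxyphenyl)oxane-3,4-diol | CC(C)(C)[Si](C)(C)O[C@@H]1CO[C@H](c2ccc(OC)c(OC)c2)[C@@H](O)[C@H]1O | intermediate
7 | (2R,3S,4S,5R)-5-[(tert-butyldimethylsilyl)oxy]-2-(3,4-dimethoxyphenyl)-4-hydroxyoxan-3-yl trifluoromethanesulfonate | CC(C)(C)[Si](C)(C)O[C@@H]1CO[C@H](c2ccc(OC)c(OC)c2)[C@@H](OS(=O)(=O)C(F)(F)F)[C@H]1O | intermediate
8 | lithium alkoxide of 7 (O– on C4) | [Li+].CC(C)(C)[Si](C)(C)O[C@@H]1CO[C@H](c2ccc(OC)c(OC)c2)[C@@H](OS(=O)(=O)C(F)(F)F)[C@H]1[O-] | intermediate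
9 | (2S,3R,4S)-4-[(tert-butyldimethylsilyl)oxy]-2-(3,4-dimethoxyphenyl)oxolane-3-carbaldehyde | CC(C)(C)[Si](C)(C)O[C@@H]1CO[C@H](c2ccc(OC)c(OC)c2)[C@H]1C=O | intermediate
10 | [(2S,3R,4S)-4-[(tert-butyldimethylsilyl)oxy]-2-(3,4-dimethoxyphenyl)oxolan-3-yl]methanol | CC(C)(C)[Si](C)(C)O[C@@H]1CO[C@H](c2ccc(OC)c(OC)c2)[C@H]1CO | intermediate
11 | 4-(benzyloxy)-3-methoxybenzyl alcohol | COc1cc(CO)ccc1OCc1ccccc1 | starting material
12 | 4-(benzyloxy)-3-methoxybenzyl bromide | COc1cc(CBr)ccc1OCc1ccccc1 | intermediate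
13 | tert-butyl{[(3S,4R,5S)-4-({[4-(benzyloxy)-3-methoxyphenyl]methoxy}methyl)-5-(3,4-dimethoxyphenyl)oxolan-3-yl]oxy}dimethylsilane | CC(C)(C)[Si](C)(C)O[C@@H]1CO[C@H](c2ccc(OC)c(OC)c2)[C@H]1COCc1ccc(OCc2ccccc2)c(OC)c1 | intermediate
14 | (3S,4S,5S)-4-({[4-(benzyloxy)-3-methoxyphenyl]methoxy}methyl)-5-(3,4-dimethoxyphenyl)oxolan-3-ol | O[C@@H]1CO[C@H](c2ccc(OC)c(OC)c2)[C@H]1COCc1ccc(OCc2ccccc2)c(OC)c1 | intermediate
15 | (4R,5S)-4-({[4-(benzyloxy)-3-methoxyphenyl]methoxy}methyl)-5-(3,4-dimethoxyphenyl)oxolan-3-one | O=C1CO[C@H](c2ccc(OC)c(OC)c2)[C@H]1COCc1ccc(OCc2ccccc2)c(OC)c1 | intermediate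
16 | 1,5-biradical (ketyl centre at C1, benzylic centre at C2) | O[C]1CO[C@H](c2ccc(OC)c(OC)c2)[C@H]1CO[CH]c1ccc(OCc2ccccc2)c(OC)c1 | intermediate
17 | (1S,2R,5R,6S)-2-[4-(benzyloxy)-3-methoxyphenyl]-6-(3,4-dimethoxyphenyl)-3,7-dioxabicyclo[3.3.0]octan-1-ol | COc1cc([C@H]2OC[C@@H]3[C@@H](c4ccc(OC)c(OC)c4)OC[C@]23O)ccc1OCc1ccccc1 | intermediate
18 | (1S,2R,5R,6S)-2-[4-(benzyloxy)-3-methoxyphenyl]-6-(3,4-dimethoxyphenyl)-3,7-dioxabicyclo[3.3.0]octan-1-yl acetate | COc1cc([C@H]2OC[C@@H]3[C@@H](c4ccc(OC)c(OC)c4)OC[C@]23OC(C)=O)ccc1OCc1ccccc1 | intermediate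
19 | (1S,2R,5R,6S)-6-(3,4-dimethoxyphenyl)-2-(4-hydroxy-3-methoxyphenyl)-3,7-dioxabicyclo[3.3.0]octan-1-yl acetate | COc1cc([C@H]2OC[C@@H]3[C@@H](c4ccc(OC)c(OC)c4)OC[C@]23OC(C)=O)ccc1O | target

Total steps: 13. Longest linear sequence: 12 (steps 1–6 and 8–13).

**Steps most likely to fail**

**Step 6.**
- What may go wrong: the reaction may leak through the ring-flipped chair (axial triflate) into a 1,2-hydride shift and over-reduction. O7 may migrate instead of C1. Hydride may displace the triflate directly.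
- Fallback: it sets out from 5 and comes back at 10. Epoxidation of 5 with mCPBA on the face opposite the aryl and silyloxy groups gives the 5-[(tert-butyldimethylsilyl)oxy]-2-(3,4-dimethoxyphenyl)-3,7-dioxabicyclo[4.1.0]heptane epoxide F2. BF3·OEt2 in CH2Cl2 at −78 °C then brings about a Meinwald epoxide-to-aldehyde ring contraction.
- Why it converges: cleavage of either C–O bond, with anti migration of the neighbouring ring bond, leads to the same aldehyde 9, with the formyl group on the face of the departed oxygen. NaBH4 in the same flask gives 10.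

**Step 11.**
- What may go wrong: α-cleavage of the excited oxolanone may outrun the hydrogen transfer. The biradical may revert to the ketone. Facial control at C2 may be poor.
- Fallback: it sets out from 15 and 12 and comes back at 17. Compound 12 and PPh3 give [4-(benzyloxy)-3-methoxybenzyl]triphenylphosphonium bromide F3. Its ylide (KN(SiMe3)2, THF) undergoes Wittig olefination with 15 to give the (Z)-benzylidene oxolane F4.
- Completion: OsO4/NMO dihydroxylation on the face opposite the C5 side chain gives the C1,C2-diol F5. Catalytic camphorsulfonic acid in CH2Cl2 ionises the benzylic C2–OH. Ether oxygen O3 captures the cation and releases its own stabilised benzyl group (debenzylative cycloetherification, stereoconvergent to the exo aryl isomer), which gives 17.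

**Step 5.**
- What may go wrong: regiocontrol may be lost (sulfonylation of the axial hydroxyl or of both), and the hydroxy triflate may ionise prematurely during handling.
- Fallback: it sets out from 6 and comes back at 10. Tin-templated sulfonylation (TsCl, Et3N, Bu2SnO 10 mol %, CH2Cl2) delivers the sulfonyl group to the equatorial oxygen of the cis-diol. The product is the storable (2R,3S,4S,5R)-5-[(tert-butyldimethylsilyl)oxy]-2-(3,4-dimethoxyphenyl)-4-hydroxyoxan-3-yl 4-methylbenzenesulfonate F1. It is contracted and reduced with LiBHEt3 in refluxing THF to 10.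

**Further compounds**

F1 | step 5 | (2R,3S,4S,5R)-5-[(tert-butyldimethylsilyl)oxy]-2-(3,4-dimethoxyphenyl)-4-hydroxyoxan-3-yl 4-methylbenzenesulfonate | CC(C)(C)[Si](C)(C)O[C@@H]1CO[C@H](c2ccc(OC)c(OC)c2)[C@@H](OS(=O)(=O)c2ccc(C)cc2)[C@H]1O
F2 | step 6 | 5-[(tert-butyldimethylsilyl)oxy]-2-(3,4-dimethoxyphenyl)-3,7-dioxabicyclo[4.1.0]heptane, oxirane oxygen trans to aryl and silyloxy groups | CC(C)(C)[Si](C)(C)O[C@@H]1CO[C@H](c2ccc(OC)c(OC)c2)[C@H]2O[C@@H]12
F3 | step 11 | [4-(benzyloxy)-3-methoxybenzyl]triphenylphosphonium bromide | [Br-].COc1cc(C[P+](c2ccccc2)(c2ccccc2)c2ccccc2)ccc1OCc1ccccc1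
F4 | step 11 | (Z)-3-[4-(benzyloxy)-3-methoxybenzylidene]-4-({[4-(benzyloxy)-3-methoxyphenyl]methoxy}methyl)-5-(3,4-dimethoxyphenyl)oxolane, ring substituents trans as in 15 | COc1cc(/C=C2\CO[C@H](c3ccc(OC)c(OC)c3)[C@H]2COCc2ccc(OCc3ccccc3)c(OC)c2)ccc1OCc1ccccc1
F5 | step 11 | (3S,4R,5S)-3-{(R)-[4-(benzyloxy)-3-methoxyphenyl](hydroxy)methyl}-4-({[4-(benzyloxy)-3-methoxyphenyl]methoxy}methyl)-5-(3,4-dimethoxyphenyl)oxolan-3-ol | COc1cc([C@@H](O)[C@@]2(O)CO[C@H](c3ccc(OC)c(OC)c3)[C@H]2COCc2ccc(OCc3ccccc3)c(OC)c2)ccc1OCc1ccccc1
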